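**Retrosynthetic overview**

1. Chain positions are numbered C1–C19 from the pentyl end (C6, C7, C9 = oxolane C2, C3, C5; C10 = carbinol carbon). Target 17 ⇐ its C10 silyl ether 16 by desilylation.
2. 16 ⇐ epoxy acrylate 11 + undecylcopper: one operation cuts Cβ–Cγ of the tetradecanoate, the ring bond O1–C2 (C6–O) and the ester bond at the C7 oxygen.
3. Enabling feature: the acyloxy oxygen on ring carbon C3 is 1,2 to the ring bond C2–O1 and 1,3 to C5–O1. The acyl carbon can therefore hold all three oxygens in a temporary 2,7,8-trioxabicyclo[3.2.1]octane orthoester (two C–O bonds absent from the target); this cage arises from the C9 acrylate of a trans C6–C7 oxirane and collapses to the oxolane with the acyl group left on the C7 oxygen, and the acrylate Cβ accepts the undecyl group.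
4. 11 ⇐ (E)-homoallylic alcohol 9 (Shi epoxidation, acryloylation); 9 ⇐ (2R,3R)-diepoxybutane 2, opened at one terminus by oct-7-enylmagnesium bromide (then O-silylation) and at the other by an (E)-hept-1-enyl aluminate.
5. Ring order: the two oxiranes of 2 are opened in steps 1 and 3, the C6–C7 oxirane is made in step 4, and in step 6 the orthoester cage forms and breaks and the oxolane, the only ring of the target, closes.

Key step: step 6

Remark: (2R,3R)-1,2:3,4-diepoxybutane (the bis-epoxide of D-threitol) and undecylmagnesium bromide solution are taken as purchasable reagents; Cα, Cβ, Cγ denote C2, C3, C4 of the acyl chain.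

**Route**

Step 1
Reactants: 1 8-bromooct-1-ene; 2 (2R,3R)-1,2:3,4-diepoxybutane
Product: 4 (1R)-1-[(2R)-oxiran-2-yl]dec-9-en-1-ol, via oct-7-enylmagnesium bromide 3 (not isolated)
Conditions: Mg, THF, 25 °C; then added slowly to 2 (3 equiv), CuI (10 mol%), THF, −40 → −20 °C; aq. NH4Cl
Reagents that add atoms: none
Why: Copper-catalysed Grignard opening of an epoxide at its terminal CH2 (SN2) leaves both stereocentres of the C2-symmetric bis-epoxide untouched, and the excess of 2 with slow addition should hold the reaction at mono-opening.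

Step 2
Reactants: 4 (1R)-1-[(2R)-oxiran-2-yl]dec-9-en-1-ol
Product: 5 tert-butyl(dimethyl){[(1R)-1-[(2R)-oxiran-2-yl]dec-9-en-1-yl]oxy}silane
Conditions: TBSCl, imidazole, DMF, 25 °C
Reagents that add atoms: tert-butyldimethylsilyl chloride, CC(C)(C)[Si](C)(C)Cl
Why: Imidazole-mediated silylation of a secondary alcohol under neutral conditions should block O10 for the key step without Payne rearrangement of the neighbouring oxirane.

Step 3
Reactants: 5 tert-butyl(dimethyl){[(1R)-1-[(2R)-oxiran-2-yl]dec-9-en-1-yl]oxy}silane; 6 hept-1-yne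
Product: 9 (6E,9R,10R)-10-{[tert-butyl(dimethyl)silyl]oxy}nonadeca-6,18-dien-9-ol, via (E)-hept-1-enyl(diisobutyl)alane 7 (not isolated), via lithium alkenylaluminate 8 (not isolated)
Conditions: 6 (1.1 equiv to Al–H), i-Bu2AlH, hexane, 50 °C; MeLi, Et2O, −30 °C; then 5, THF, −30 → 25 °C; H2O work-up
Reagents that add atoms: none
Why: syn-Hydroalumination of the terminal alkyne gives the (E)-alkenylalane, whose methyl ate complex should transfer the alkenyl group with retention of geometry to the unsubstituted oxirane carbon (alkenylaluminate epoxide opening), freeing the C9 hydroxyl and leaving C9 and C10 untouched.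

Step 4
Reactants: 9 (6E,9R,10R)-10-{[tert-butyl(dimethyl)silyl]oxy}nonadeca-6,18-dien-9-ol
Product: 10 (2R,3R)-3-{[tert-butyl(dimethyl)silyl]oxy}-1-[(2R,3R)-3-pentyloxiran-2-yl]dodec-11-en-2-ol
Conditions: D-fructose-derived Shi ketone (30 mol%), Oxone, K2CO3, n-Bu4NHSO4, MeCN–dimethoxymethane/aq. borate buffer (pH 10.5), 0 °C
Reagents that add atoms: potassium peroxymonosulfate (Oxone), [K+].[O-]S(=O)(=O)OO
Why: In the Shi epoxidation the chiral dioxirane should attack the trans-disubstituted C6=C7 bond through the spiro transition state to set the (6R,7R)-oxirane under reagent control, while the monosubstituted C18=C19 bond reacts much more slowly.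

Step 5
Reactants: 10 (2R,3R)-3-{[tert-butyl(dimethyl)silyl]oxy}-1-[(2R,3R)-3-pentyloxiran-2-yl]dodec-11-en-2-ol
Product: 11 (2R,3R)-3-{[tert-butyl(dimethyl)silyl]oxy}-1-[(2R,3R)-3-pentyloxiran-2-yl]dodec-11-en-2-yl prop-2-enoate
Conditions: acryloyl chloride, i-Pr2NEt, CH2Cl2, −20 → 0 °C
Reagents that add atoms: acryloyl chloride, C=CC(=O)Cl
Why: Acylation of the secondary C9 alcohol by an acid chloride under amine base should leave the oxirane, the silyl ether and the alkene untouched.

Step 6
Reactants: 11 (2R,3R)-3-{[tert-butyl(dimethyl)silyl]oxy}-1-[(2R,3R)-3-pentyloxiran-2-yl]dodec-11-en-2-yl prop-2-enoate; 12 undecylmagnesium bromide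
Product: 16 (2S,3S,5R)-5-[(1R)-1-{[tert-butyl(dimethyl)silyl]oxy}dec-9-en-1-yl]-2-pentyloxolan-3-yl tetradecanoate, via orthoacrylate cage 13 (not isolated), via oxolanyl acrylate 14 (not isolated), via undecylcopper 15 (not isolated)
Conditions: BF3·OEt2 (1.5 equiv), CH2Cl2, −78 → −20 °C; then transferred into 15 [3 equiv; from 12, CuI, THF–Et2O, −40 °C, then BF3·OEt2, −78 °C], −78 → −40 °C; aq. NH4Cl
Reagents that add atoms: none
Why: Proposed new method: BF3 activates the oxirane of 11 and the acrylate carbonyl oxygen opens it at C7 (6-exo-tet, inversion), the resulting 1,3-dioxan-2-ylium ion being caught by the freed C6 oxygen as orthoacrylate cage 13; BF3 then re-ionises 13 by cleaving its bond to the C9 oxygen, and that oxygen displaces the C6–O bond of the strained five-membered 1,3-dioxolan-2-ylium ion from the rear (5-exo-tet SN2, inversion at C6), which closes the oxolane and leaves the acrylate on the C7 oxygen (14). Undecylcopper–BF3 (15) then adds 1,4 to the BF3-bound acrylate and forms the Cβ–Cγ bond of the tetradecanoate, protonation of the enolate on work-up giving 16. The closest known reaction types are the Lewis acid-induced epoxy ester–orthoester rearrangement of homoallylic epoxy esters to 2,7,8-trioxabicyclo[3.2.1]octanes, the orthoester–cyclic ether rearrangement of 1,2,4-triol orthoesters to 3-acyloxyoxolanes and the BF3-mediated conjugate addition of alkylcopper reagents to acrylic esters; new is their merger in one flask with an acrylate as the migrating acyl group. The two new ring stereocentres (C6 and C7) arise by one inversion each of the (6R,7R)-oxirane, so the Shi epoxidation alone fixes the 2,3-cis-2,5-trans pattern, while C9 and C10 are carried through unchanged because the C9–O bond is never broken. The step needs attack of the C9 oxygen at C6 instead of attack of the C6 oxygen at C9 (secured by the greater strain of the five-membered acyloxonium ion and by the bulky silyloxy group next to C9, which also keeps O10 from taking part) and 1,4- instead of 1,2-addition (secured by the soft organocopper at −78 °C). The organocopper is introduced only after the oxirane is consumed, since it would otherwise open it.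

Step 7
Reactants: 16 (2S,3S,5R)-5-[(1R)-1-{[tert-butyl(dimethyl)silyl]oxy}dec-9-en-1-yl]-2-pentyloxolan-3-yl tetradecanoate
Product: 17 (2S,3S,5R)-5-[(1R)-1-hydroxydec-9-en-1-yl]-2-pentyloxolan-3-yl tetradecanoate
Conditions: HF·pyridine, pyridine, THF, 0 → 25 °C
Reagents that add atoms: none
Why: Fluoride cleavage of the silyl ether under buffered, weakly acidic conditions should free the C10 hydroxyl without touching the ester, the oxolane or the alkene and without acyl migration.

**Compound list**

1 | 8-bromooct-1-ene | C=CCCCCCCBr | starting material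
2 | (2R,3R)-1,2:3,4-diepoxybutane [(2R,2'R)-2,2'-bioxirane] | C1O[C@H]1[C@H]1CO1 | starting material
3 | oct-7-enylmagnesium bromide (not isolated) | C=CCCCCCC[Mg]Br | intermediate
4 | (1R)-1-[(2R)-oxiran-2-yl]dec-9-en-1-ol | C=CCCCCCCC[C@@H](O)[C@H]1CO1 | intermediate
5 | tert-butyl(dimethyl){[(1R)-1-[(2R)-oxiran-2-yl]dec-9-en-1-yl]oxy}silane | C=CCCCCCCC[C@@H](O[Si](C)(C)C(C)(C)C)[C@H]1CO1 | intermediate
6 | hept-1-yne | CCCCCC#C | starting material
7 | (E)-hept-1-enyl(diisobutyl)alane (not isolated) | CCCCC/C=C/[Al](CC(C)C)CC(C)C | intermediate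
8 | lithium (E)-hept-1-enyl(methyl)diisobutylaluminate (not isolated) | [Li+].CCCCC/C=C/[Al-](C)(CC(C)C)CC(C)C | intermediate
9 | (6E,9R,10R)-10-{[tert-butyl(dimethyl)silyl]oxy}nonadeca-6,18-dien-9-ol | C=CCCCCCCC[C@@H](O[Si](C)(C)C(C)(C)C)[C@H](O)C/C=C/CCCCC | intermediate
10 | (2R,3R)-3-{[tert-butyl(dimethyl)silyl]oxy}-1-[(2R,3R)-3-pentyloxiran-2-yl]dodec-11-en-2-ol | C=CCCCCCCC[C@@H](O[Si](C)(C)C(C)(C)C)[C@H](O)C[C@H]1O[C@@H]1CCCCC | intermediate
11 | (2R,3R)-3-{[tert-butyl(dimethyl)silyl]oxy}-1-[(2R,3R)-3-pentyloxiran-2-yl]dodec-11-en-2-yl prop-2-enoate | C=CCCCCCCC[C@@H](O[Si](C)(C)C(C)(C)C)[C@H](OC(=O)C=C)C[C@H]1O[C@@H]1CCCCC | intermediate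
12 | undecylmagnesium bromide | CCCCCCCCCCC[Mg]Br | starting material
13 | (3R,5S,6R)-1-ethenyl-6-pentyl-3-[(1R)-1-{[tert-butyl(dimethyl)silyl]oxy}dec-9-en-1-yl]-2,7,8-trioxabicyclo[3.2.1]octane, C1 fixed by the cage (not isolated) | C=C[C@@]12O[C@H](CCCCC)[C@@H](O1)C[C@@H](O2)[C@H](O[Si](C)(C)C(C)(C)C)CCCCCCCC=C | intermediate
14 | (2S,3S,5R)-5-[(1R)-1-{[tert-butyl(dimethyl)silyl]oxy}dec-9-en-1-yl]-2-pentyloxolan-3-yl prop-2-enoate (not isolated) | C=CCCCCCCC[C@@H](O[Si](C)(C)C(C)(C)C)[C@H]1C[C@H](OC(=O)C=C)[C@H](CCCCC)O1 | intermediate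
15 | undecylcopper, used as its BF3 complex (not isolated) | CCCCCCCCCCC[Cu] | intermediate
16 | (2S,3S,5R)-5-[(1R)-1-{[tert-butyl(dimethyl)silyl]oxy}dec-9-en-1-yl]-2-pentyloxolan-3-yl tetradecanoate | C=CCCCCCCC[C@@H](O[Si](C)(C)C(C)(C)C)[C@H]1C[C@H](OC(=O)CCCCCCCCCCCCC)[C@H](CCCCC)O1 | intermediate
17 | (2S,3S,5R)-5-[(1R)-1-hydroxydec-9-en-1-yl]-2-pentyloxolan-3-yl tetradecanoate | C=CCCCCCCC[C@@H](O)[C@H]1C[C@H](OC(=O)CCCCCCCCCCCCC)[C@H](CCCCC)O1 | target

**Step count and risks**

Total step count: 7. Longest linear sequence: 7 steps (1/2 → 17).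

Steps most likely to fail:

Step 6 (Proposed new method).
- What may go wrong: closure in the wrong mode (the C6 oxygen attacking C9 of the six-membered acyloxonium ion, which would invert C9), participation of the silyl ether oxygen in the oxirane opening, cationic oligomerisation of the vinyl-substituted acyloxonium ion, or 1,2-addition and enolate oligomerisation in the organocopper stage.
- Fallback (known chemistry, each event run and checked separately with a saturated migrating acyl group): it sets out from 10. Acetylation (Ac2O, pyridine) should give the epoxy acetate F1. Zirconocene dichloride/silver perchlorate-catalysed epoxy ester–orthoester rearrangement should give the orthoacetate cage F2. BF3·OEt2 (CH2Cl2, 0 °C) should convert it into the 3-acetoxyoxolane F3. Methanolysis (K2CO3, MeOH) should give the oxolan-3-ol F4. Acryloyl chloride/i-Pr2NEt should then give 14, now isolated. A tin hydride Giese reaction with 1-iodoundecane (Bu3SnH, AIBN, benzene, 80 °C) should form the Cβ–Cγ bond and return to the route at 16.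

Step 3.
- What may go wrong: sluggish opening of the hindered silyloxy-substituted oxirane, transfer of a methyl or isobutyl group instead of the alkenyl group, or hydride delivery from residual Al–H.
- Fallback: it sets out from 5. Lithium hept-1-ynide (from 6, n-BuLi) with BF3·OEt2 (THF, −78 °C) should open the oxirane at its terminal carbon to the homopropargylic alcohol F5. Dissolving-metal reduction (Na, NH3/THF, −40 °C), which leaves the terminal alkene and the silyl ether alone, should give the (E)-alkene and return at 9.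

Step 4.
- What may go wrong: incomplete facial selectivity at C6=C7, partial oxidation of the terminal alkene, or acid-induced 5-endo closure of the epoxy alcohol during isolation.
- Fallback: it sets out from 9. The non-directed dioxirane is replaced by a hydroxyl-directed, ligand-controlled epoxidation (chiral bis-hydroxamic acid–tungsten or hafnium catalyst with aqueous H2O2 or cumene hydroperoxide). The C9 hydroxyl binds the metal and should deliver the oxidant only to the C6=C7 bond; the fallback returns at 10.

Further compounds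
F1 | step 6 | (2R,3R)-3-{[tert-butyl(dimethyl)silyl]oxy}-1-[(2R,3R)-3-pentyloxiran-2-yl]dodec-11-en-2-yl acetate | C=CCCCCCCC[C@@H](O[Si](C)(C)C(C)(C)C)[C@H](OC(C)=O)C[C@H]1O[C@@H]1CCCCC
F2 | step 6 | (3R,5S,6R)-1-methyl-6-pentyl-3-[(1R)-1-{[tert-butyl(dimethyl)silyl]oxy}dec-9-en-1-yl]-2,7,8-trioxabicyclo[3.2.1]octane | C[C@@]12O[C@H](CCCCC)[C@@H](O1)C[C@@H](O2)[C@H](O[Si](C)(C)C(C)(C)C)CCCCCCCC=C
F3 | step 6 | (2S,3S,5R)-5-[(1R)-1-{[tert-butyl(dimethyl)silyl]oxy}dec-9-en-1-yl]-2-pentyloxolan-3-yl acetate | C=CCCCCCCC[C@@H](O[Si](C)(C)C(C)(C)C)[C@H]1C[C@H](OC(C)=O)[C@H](CCCCC)O1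
F4 | step 6 | (2S,3S,5R)-5-[(1R)-1-{[tert-butyl(dimethyl)silyl]oxy}dec-9-en-1-yl]-2-pentyloxolan-3-ol | C=CCCCCCCC[C@@H](O[Si](C)(C)C(C)(C)C)[C@H]1C[C@H](O)[C@H](CCCCC)O1
F5 | step 3 | (9R,10R)-10-{[tert-butyl(dimethyl)silyl]oxy}nonadec-18-en-6-yn-9-ol | C=CCCCCCCC[C@@H](O[Si](C)(C)C(C)(C)C)[C@H](O)CC#CCCCCC
F0 | step 4 | none | none
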